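**Retrosynthetic overview**

1. Labels used for orientation: indoline ring B = N1–C2–C7, fused to benzene ring A (C7 is the benzylic carbon with CO2Me); cyclohexane ring C = C2–C16(CO2Me)–C17–C20–C19–C18; pyrrolidine = N4–C3–C14–C15(OH)–C20; azocine arm = C7–C6–C5–N4.
2. Disconnections, last to first: C16–H (hydrogenation of C16=C17), N4–C5 (N-alkylation, azocine), C7–C6 (ester-tethered enolate alkylation), and the key bond C2–C7.
3. Enabling feature: in ring C, C2 is the N1-bearing terminus of an allyl unit C17(O)–C16(CO2R)=C2, and C7 is a benzylic ester CH2 held on N1 through ring A. Palladium ionises C17–O and C7 attacks C2 (5-exo), which closes ring B, relays the C17 configuration to C2 and moves the alkene to C16=C17.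
4. The 2-bromoethyl ester on C16 then delivers C6–C5 to C7 from the C16 face (temporary seven-membered lactone), and HBr opens it to the C5 bromide for N4. The one catalytically set centre, C15, relays to C20 (trans alkylation), C17 (O15-directed reduction), C2, C7 and C16.
5. Ring order: pyrrolidine (from a 3-oxoproline ester) → ring C (Blaise/Dieckmann) → ring B (key step; ring A joined beforehand by enaminone formation) → temporary lactone → azocine.

Key step: step 10

Assumption: 1 epimerises at C2 under the hydrogenation conditions, and the C2 configuration of 2 does not matter because that carbon (later C20) is reset in step 2; 7 is liberated from its commercial hydrochloride just before use.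

**Step 1**
Reactants: 1 1-tert-butyl 2-methyl 3-oxopyrrolidine-1,2-dicarboxylate
Product: 2 1-tert-butyl 2-methyl (3R)-3-hydroxypyrrolidine-1,2-dicarboxylate
Conditions: H2 (50 atm), RuCl2[(R)-BINAP](DMF)n (1 mol %), MeOH/CH2Cl2, 50 °C
Reagents that add atoms: none
Why: Noyori asymmetric hydrogenation of a β-keto ester, in which the ester-chelated ruthenium hydride should reduce one ketone face and set C15 as R (ligand enantiomer chosen by analogy with simple β-keto esters).

**Step 2**
Reactants: 2 1-tert-butyl 2-methyl (3R)-3-hydroxypyrrolidine-1,2-dicarboxylate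
Product: 3 1-tert-butyl 2-methyl (2S,3R)-2-(2-cyanoethyl)-3-hydroxypyrrolidine-1,2-dicarboxylate
Conditions: LiN(iPr)2 (2.2 equiv), THF, −78 → −30 °C; acrylonitrile (1.2 equiv), −78 °C; AcOH
Reagents that add atoms: acrylonitrile (C=CC#N)
Why: Fráter–Seebach alkylation in its Michael variant, in which the alkoxide–enolate dianion cannot β-eliminate and should add to acrylonitrile anti to the C15 alkoxide, so that the new chain (C19–C18–C2) is trans to O15 and the ester carbon (future C17) cis to it, which sets C20.

**Step 3**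
Reactants: 3 1-tert-butyl 2-methyl (2S,3R)-2-(2-cyanoethyl)-3-hydroxypyrrolidine-1,2-dicarboxylate
Product: 4 1-tert-butyl 2-methyl (2S,3R)-2-(5-tert-butoxy-3,5-dioxopentyl)-3-hydroxypyrrolidine-1,2-dicarboxylate
Conditions: activated Zn (5 equiv), BrCH2CO2tBu (3 equiv, slow addition), THF, 65 °C; then 1 M aq. HCl, rt
Reagents that add atoms: tert-butyl bromoacetate (CC(C)(C)OC(=O)CBr); water (O)
Why: Blaise reaction, in which the Reformatsky reagent adds to the nitrile and the zinc enaminate is hydrolysed to the β-keto ester while the hindered quaternary ester and the carbamate should stay untouched.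

**Step 4**
Reactants: 4 1-tert-butyl 2-methyl (2S,3R)-2-(5-tert-butoxy-3,5-dioxopentyl)-3-hydroxypyrrolidine-1,2-dicarboxylate
Product: 5 di-tert-butyl (4R,5S)-4-hydroxy-6,8-dioxo-1-azaspiro[4.5]decane-1,7-dicarboxylate
Conditions: KOtBu (2.2 equiv), THF, 0 °C → rt; then cold 1 M aq. HCl
Reagents that add atoms: none
Why: Dieckmann condensation (6-exo-trig acylation of the β-keto ester carbon C16 by the methyl ester C17), driven by formation of the stabilised tricarbonyl enolate, closes ring C without touching C15 or C20.

**Step 5**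
Reactants: 5 di-tert-butyl (4R,5S)-4-hydroxy-6,8-dioxo-1-azaspiro[4.5]decane-1,7-dicarboxylate
Product: 6 7-(2-bromoethyl) 1-tert-butyl (4R,5S)-4-hydroxy-6,8-dioxo-1-azaspiro[4.5]decane-1,7-dicarboxylate
Conditions: BrCH2CH2OH (8 equiv), toluene, 110 °C, 4 Å MS
Reagents that add atoms: 2-bromoethanol (OCCBr)
Why: thermal ester exchange of a tert-butyl β-keto ester through its acylketene (loss of tert-butanol), trapped by the excess primary alcohol, should install the 2-bromoethyl ester on C16 that later serves as the tether.

**Step 6**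
Reactants: 6 7-(2-bromoethyl) 1-tert-butyl (4R,5S)-4-hydroxy-6,8-dioxo-1-azaspiro[4.5]decane-1,7-dicarboxylate; 7 methyl (2-aminophenyl)acetate
Product: 8 N-aryl enaminone (arylamino group on C2, ketone at C17)
Conditions: 7 (1.1 equiv), AcOH (10 mol %), 4 Å MS, toluene, 40 °C
Reagents that add atoms: none
Why: enaminone formation from an aniline and a 2-acyl-1,3-dione, in which the amine should attack the unhindered C2 carbonyl and not the neopentyl C17 carbonyl next to the spiro centre, joins ring A to ring C through N1.

**Step 7**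
Reactants: 8 N-aryl enaminone
Product: 9 N-(methoxycarbonyl) N-aryl enaminone (vinylogous imide)
Conditions: LiN(SiMe3)2 (1.05 equiv), THF, −78 °C; ClCO2Me (1.2 equiv), −78 → 0 °C
Reagents that add atoms: methyl chloroformate (COC(=O)Cl)
Why: N-acylation of the enaminone anion, in which one equivalent of base removes only the vinylogous-amide N–H (far more acidic than O15–H or the benzylic CH2), should install the carbamate of the target and make the C17 ketone reducible.

**Step 8**
Reactants: 9 N-(methoxycarbonyl) N-aryl enaminone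
Product: 10 allylic alcohol with O15 acetate (C17–OH cis to N4)
Conditions: SmI2 (30 mol %), CH3CHO (10 equiv), THF, −10 °C, dark
Reagents that add atoms: acetaldehyde (CC=O)
Why: Evans–Tishchenko reduction, in which the samarium-bound hemiacetal of O15 with acetaldehyde transfers hydride intramolecularly to the C17 ketone from the O15 face, should give the product with C17–OH on the face of N4 and leave O15 as its acetate.

**Step 9**
Reactants: 10 allylic alcohol with O15 acetate
Product: 11 allylic tert-butyl carbonate
Conditions: Boc2O (3 equiv), DMAP (20 mol %), Et3N (2 equiv), CH2Cl2, rt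
Reagents that add atoms: di-tert-butyl dicarbonate (CC(C)(C)OC(=O)OC(=O)OC(C)(C)C)
Why: acylation of the hindered allylic alcohol gives a carbonate leaving group that releases tert-butoxide as the internal base of step 10, with no change at any stereocentre.

**Step 10**
Reactants: 11 allylic tert-butyl carbonate
Product: 13 bridged seven-membered lactone of the spiroindoline, via spiroindoline ester 12 (not isolated)
Conditions: Pd(PPh3)4 (10 mol %), THF, 50 °C; then KOtBu (1.3 equiv), −20 → 25 °C
Reagents that add atoms: none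
Why: Zerovalent palladium ionises the allylic carbonate with inversion to a π-allyl complex (C17–C16–C2) on the face opposite O17, the released tert-butoxide deprotonates the arylacetate CH2 (C7), and the enolate attacks the amido-substituted terminus C2 anti to palladium (intramolecular Tsuji–Trost allylic alkylation), forming C2–C7 and closing ring B in a 5-exo mode. The one selectivity the step needs, C2 against C17, is secured by the N1–aryl tether, because attack at C17 would put a trans double bond into a seven-membered ring. The double inversion transfers the C17 configuration to C2, so that C7 stands on the face of N4, and the double bond ends at C16=C17 in conjugation with the ester. KOtBu then regenerates the C7 enolate of 12, which is alkylated by the 2-bromoethyl ester on C16 (7-exo-tet enolate alkylation closing the lactone). This tether reaches only the face of C7 that is syn to C16, so C6 ends cis to C16 and the C7 ester cis to C18, which fixes the second quaternary centre. The closest known reaction types are the intramolecular palladium-catalysed allylic alkylation of allylic carbonates by ester enolates with 1,3-chirality transfer and the lactone-forming alkylation of ester enolates.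

**Step 11**
Reactants: 13 bridged seven-membered lactone of the spiroindoline
Product: 14 bromoethyl triester, hydrobromide of the free pyrrolidine
Conditions: AcBr (15 equiv), MeOH, 0 → 45 °C; evaporate; Me3SiCHN2 (3 equiv), MeOH/toluene, 0 °C
Reagents that add atoms: acetyl bromide (CC(=O)Br), source of HBr; (trimethylsilyl)diazomethane (C[Si](C)(C)C=[N+]=[N-])
Why: anhydrous HBr should cleave the N-Boc group and the acetate and open the lactone to the primary bromide (alkyl–oxygen cleavage of a protonated lactone, the classical route to ω-bromo esters), and the acid left is methylated by Me3SiCHN2; a detour through methanolysis and relactonisation onto the C7 ester converges on the same product.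

**Step 12**
Reactants: 14 bromoethyl triester, hydrobromide of the free pyrrolidine
Product: 15 azocine enoate (16,17-didehydro target)
Conditions: K2CO3 (4 equiv), MeCN (0.01 M), 60 °C
Reagents that add atoms: none
Why: intramolecular N-alkylation (8-exo-tet) of the secondary amine N4 by the primary bromide C5 closes the azocine, which is possible because N4 and C7 are cis on ring C, and no stereocentre is affected.

**Step 13**
Reactants: 15 azocine enoate
Product: 16 target CNP0144467.2
Conditions: H2 (3 atm), PtO2 (10 mol %), EtOAc, rt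
Reagents that add atoms: none
Why: catalytic hydrogenation of the trisubstituted enoate, in which the face of C16=C17 under the azocine bridge (C6–C5) is shielded, should add hydrogen from the face of the C18–C19 bridge and leave the C16 ester syn to the azocine bridge as in the target.

**Compound list**

1 | 1-tert-butyl 2-methyl 3-oxopyrrolidine-1,2-dicarboxylate | COC(=O)C1N(C(=O)OC(C)(C)C)CCC1=O | starting material
2 | 1-tert-butyl 2-methyl (3R)-3-hydroxypyrrolidine-1,2-dicarboxylate (C2 epimers) | COC(=O)C1N(C(=O)OC(C)(C)C)CC[C@H]1O | intermediate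
3 | 1-tert-butyl 2-methyl (2S,3R)-2-(2-cyanoethyl)-3-hydroxypyrrolidine-1,2-dicarboxylate (cyanoethyl trans to OH) | COC(=O)[C@@]1(CCC#N)N(C(=O)OC(C)(C)C)CC[C@H]1O | intermediate
4 | 1-tert-butyl 2-methyl (2S,3R)-2-(5-tert-butoxy-3,5-dioxopentyl)-3-hydroxypyrrolidine-1,2-dicarboxylate | COC(=O)[C@@]1(CCC(=O)CC(=O)OC(C)(C)C)N(C(=O)OC(C)(C)C)CC[C@H]1O | intermediate
5 | di-tert-butyl (4R,5S)-4-hydroxy-6,8-dioxo-1-azaspiro[4.5]decane-1,7-dicarboxylate (enolised, C7 unassigned) | CC(C)(C)OC(=O)C1C(=O)CC[C@]2(C1=O)N(C(=O)OC(C)(C)C)CC[C@H]2O | intermediate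
6 | 7-(2-bromoethyl) 1-tert-butyl (4R,5S)-4-hydroxy-6,8-dioxo-1-azaspiro[4.5]decane-1,7-dicarboxylate | BrCCOC(=O)C1C(=O)CC[C@]2(C1=O)N(C(=O)OC(C)(C)C)CC[C@H]2O | intermediate
7 | methyl (2-aminophenyl)acetate | COC(=O)Cc1ccccc1N | starting material
8 | 7-(2-bromoethyl) 1-tert-butyl (4R,5S)-4-hydroxy-8-{[2-(2-methoxy-2-oxoethyl)phenyl]amino}-6-oxo-1-azaspiro[4.5]dec-7-ene-1,7-dicarboxylate | BrCCOC(=O)C1=C(Nc3ccccc3CC(=O)OC)CC[C@]2(C1=O)N(C(=O)OC(C)(C)C)CC[C@H]2O | intermediate
9 | 7-(2-bromoethyl) 1-tert-butyl (4R,5S)-4-hydroxy-8-{(methoxycarbonyl)[2-(2-methoxy-2-oxoethyl)phenyl]amino}-6-oxo-1-azaspiro[4.5]dec-7-ene-1,7-dicarboxylate | BrCCOC(=O)C1=C(N(C(=O)OC)c3ccccc3CC(=O)OC)CC[C@]2(C1=O)N(C(=O)OC(C)(C)C)CC[C@H]2O | intermediate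
10 | 7-(2-bromoethyl) 1-tert-butyl (4R,6S)-4-(acetyloxy)-6-hydroxy-8-{(methoxycarbonyl)[2-(2-methoxy-2-oxoethyl)phenyl]amino}-1-azaspiro[4.5]dec-7-ene-1,7-dicarboxylate (spiro carbon as in 9; the new C17–OH cis to N4, trans to C15) | BrCCOC(=O)C1=C(N(C(=O)OC)c3ccccc3CC(=O)OC)CC[C@]2([C@H]1O)N(C(=O)OC(C)(C)C)CC[C@H]2OC(C)=O | intermediate
11 | tert-butyl carbonate of 10 at the C17 hydroxyl (6-[(tert-butoxycarbonyl)oxy] in place of 6-hydroxy) | BrCCOC(=O)C1=C(N(C(=O)OC)c3ccccc3CC(=O)OC)CC[C@]2([C@H]1OC(=O)OC(C)(C)C)N(C(=O)OC(C)(C)C)CC[C@H]2OC(C)=O | intermediate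
12 | spiroindoline ester: N1-(methoxycarbonyl)indoline spiro-fused at C2 to ring C, C7 bearing H and CO2Me (C7 epimers), C16=C17 enoate as 2-bromoethyl ester, N4-Boc, O15 acetate, C7 on the N4 face of ring C | BrCCOC(=O)C1=C[C@@]2(CC[C@@]13N(C(=O)OC)c1ccccc1C3C(=O)OC)N(C(=O)OC(C)(C)C)CC[C@H]2OC(C)=O | intermediate (not isolated)
13 | bridged lactone: as 12 but C7 quaternary, its C6H2–C5H2–O chain closing a seven-membered lactone onto the C16 carboxyl (C6 syn to C16, C7–CO2Me syn to C18) | O=C1OCC[C@]2(C(=O)OC)c3ccccc3N(C(=O)OC)[C@@]24CC[C@]5(C=C14)N(C(=O)OC(C)(C)C)CC[C@H]5OC(C)=O | intermediate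
14 | bromoethyl triester hydrobromide: spiroindoline with C7(CO2Me)(CH2CH2Br), methyl C16=C17 enoate, N1-CO2Me, free N4–H (as HBr salt) and free C15–OH | COC(=O)C1=C[C@@]2(CC[C@@]13N(C(=O)OC)c1ccccc1[C@@]3(C(=O)OC)CCBr)NCC[C@H]2O.Br | intermediate
15 | azocine enoate: the target skeleton with a C16=C17 double bond | COC(=O)C1=C[C@@]23CC[C@@]14N(C(=O)OC)c1ccccc1[C@@]4(C(=O)OC)CCN2CC[C@H]3O | intermediate
16 | CNP0144467.2 | COC(=O)[C@@H]1C[C@@]23CC[C@@]14N(C(=O)OC)c1ccccc1[C@@]4(C(=O)OC)CCN2CC[C@H]3O | target

**Step count and risks**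

Total step count: 13. Longest linear sequence: 13 (steps 1–13; 7 is purchased).

The three steps most likely to fail:

Step 10. β-Hydride elimination from the hindered π-allyl complex, or failure of the tetrasubstituted allylic carbonate to ionise, may outrun carbon–carbon bond formation at the fully substituted terminus. The fallback makes C2–C7 by a [3,3] shift that delivers carbon to the same face and closes ring B afterwards. It sets out from 6. Ammonium acetate in THF should give the primary enaminone F1, and LiN(SiMe3)2/ClCO2Me its N-(methoxycarbonyl) derivative F2. The Evans–Tishchenko conditions of step 8 then give the allylic alcohol F3. Esterification with (2-iodophenyl)acetic acid (DCC, DMAP) gives the allylic arylacetate F4. Its Ireland–Claisen rearrangement (LiN(SiMe3)2 2.2 equiv, Me3SiCl, THF, −78 → 60 °C) should form C2–C7 on the face of the departing C17–O bond and give the rearranged acid F5. Me3SiCHN2 gives the methyl ester F6. A Goldberg amidation (CuI, N,N′-dimethylethylenediamine, K3PO4, toluene, 100 °C) closes the indoline to 12, which is treated with KOtBu as in step 10; the route is rejoined at 13.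

Step 8. Hydride transfer to the deactivated vinylogous-imide carbonyl may not occur, or the acetyl group may migrate from O15 to O17. The fallback sets out from 9. Evans–Saksena reduction (Me4NBH(OAc)3, AcOH/MeCN, −20 °C), with the same internal delivery from O15, should give the diol F7. Acetylation of both hydroxyls (Ac2O, DMAP, pyridine) gives the diacetate F8. Only its allylic acetate ionises, so F8 is taken through step 10 with the arylacetate first deprotonated by LiN(SiMe3)2 (1.0 equiv, −78 °C) before Pd(PPh3)4 is added; the route is rejoined at 13.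

Step 2. Anionic oligomerisation of acrylonitrile, or cyanoethylation at the alkoxide oxygen, may compete with C-alkylation. The fallback sets out from 2. The dianion is alkylated with allyl bromide, the standard electrophile of this alkylation, to the allyl compound F9. Hydroboration–oxidation (9-BBN; NaBO3) gives the diol F10. TEMPO/PhI(OAc)2 oxidises the primary alcohol and closes the δ-lactone F11 with O15. The lithium enolate of tert-butyl acetate (2.5 equiv, THF, −78 °C) opens the lactone to the β-keto ester, and the route is rejoined at 4.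

**Further compounds**

F1 | step 10 | 7-(2-bromoethyl) 1-tert-butyl (4R,5S)-8-amino-4-hydroxy-6-oxo-1-azaspiro[4.5]dec-7-ene-1,7-dicarboxylate | BrCCOC(=O)C1=C(N)CC[C@]2(C1=O)N(C(=O)OC(C)(C)C)CC[C@H]2O
F2 | step 10 | 7-(2-bromoethyl) 1-tert-butyl (4R,5S)-4-hydroxy-8-[(methoxycarbonyl)amino]-6-oxo-1-azaspiro[4.5]dec-7-ene-1,7-dicarboxylate | BrCCOC(=O)C1=C(NC(=O)OC)CC[C@]2(C1=O)N(C(=O)OC(C)(C)C)CC[C@H]2O
F3 | step 10 | 7-(2-bromoethyl) 1-tert-butyl (4R,6S)-4-(acetyloxy)-6-hydroxy-8-[(methoxycarbonyl)amino]-1-azaspiro[4.5]dec-7-ene-1,7-dicarboxylate (C17–OH cis to N4) | BrCCOC(=O)C1=C(NC(=O)OC)CC[C@]2([C@H]1O)N(C(=O)OC(C)(C)C)CC[C@H]2OC(C)=O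
F4 | step 10 | (2-iodophenyl)acetate ester of F3 at the C17 hydroxyl | BrCCOC(=O)C1=C(NC(=O)OC)CC[C@]2([C@H]1OC(=O)Cc3ccccc3I)N(C(=O)OC(C)(C)C)CC[C@H]2OC(C)=O
F5 | step 10 | rearranged acid: C2 bearing NHCO2Me and CH(2-iodophenyl)CO2H (C7 epimers), C16=C17 2-bromoethyl enoate, N4-Boc, O15 acetate | BrCCOC(=O)C1=C[C@@]2(CC[C@]1(NC(=O)OC)C(C(=O)O)c1ccccc1I)N(C(=O)OC(C)(C)C)CC[C@H]2OC(C)=O
F6 | step 10 | methyl ester of F5 | BrCCOC(=O)C1=C[C@@]2(CC[C@]1(NC(=O)OC)C(C(=O)OC)c1ccccc1I)N(C(=O)OC(C)(C)C)CC[C@H]2OC(C)=O
F7 | step 8 | diol: 10 with free 4-hydroxyl in place of the acetate | BrCCOC(=O)C1=C(N(C(=O)OC)c3ccccc3CC(=O)OC)CC[C@]2([C@H]1O)N(C(=O)OC(C)(C)C)CC[C@H]2O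
F8 | step 8 | diacetate of F7 | BrCCOC(=O)C1=C(N(C(=O)OC)c3ccccc3CC(=O)OC)CC[C@]2([C@H]1OC(C)=O)N(C(=O)OC(C)(C)C)CC[C@H]2OC(C)=O
F9 | step 2 | 1-tert-butyl 2-methyl (2S,3R)-3-hydroxy-2-(prop-2-en-1-yl)pyrrolidine-1,2-dicarboxylate | COC(=O)[C@@]1(CC=C)N(C(=O)OC(C)(C)C)CC[C@H]1O
F10 | step 2 | 1-tert-butyl 2-methyl (2S,3R)-3-hydroxy-2-(3-hydroxypropyl)pyrrolidine-1,2-dicarboxylate | COC(=O)[C@@]1(CCCO)N(C(=O)OC(C)(C)C)CC[C@H]1O
F11 | step 2 | δ-lactone of F10: trans-fused pyrano[3,2-b]pyrrol-5-one with the methyl ester at the ring-fusion carbon and N-Boc | COC(=O)[C@]12CCC(=O)O[C@@H]1CCN2C(=O)OC(C)(C)C
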